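## Structural features

The target is a melampolide-type germacranolide: a cyclodeca-1(10),4-diene (C1–C10) fused across C6–C7 to an α-methylene-γ-butyrolactone (O on C6, C12 carbonyl, C11=C13). The C1=C10 alkene (carrying C14) is ring-cis and the C4=C5 alkene (carrying C15) is ring-trans, and the lactone is trans-fused. C6 (R), C7 (R) and C8 (R) are contiguous: the C7 side chain is trans to O6 and cis to the free C8 hydroxyl. C2 (S) is an isolated allylic centre carrying the angelate, and C15 is a primary allylic acetate. Fragile groups are the α-methylene lactone (Michael acceptor, base-labile), the angelate (Z to E isomerisation), the skipped diene in a medium ring (acid-induced transannular cyclisation, Cope rearrangement) and the 8-hydroxyl next to the lactone (relactonisation). The real difficulty is a ten-membered ring with one cis and one trans trisubstituted alkene, together with four oxygens (O2, O6/O12, O8, O15) that must be told apart. The key step exploits the six atoms C10–C1–C2–C3–C4–C5 with oxygen on C2: they are ring A of a cis-fused 2-siloxyhexalin (diene C1=C2–C3=C4, shared bond C5–C10), whose conrotatory photochemical opening gives exactly one ring-cis and one ring-trans terminal alkene. Ring B of that hexalin (C5–C10) carries the C6–C8 triad, which maps onto C3–C5 of quinic acid (C3 = C6, C4 = C7, C5 = C8, C1 = C10).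

## Logic of the disconnections

38 to 37 to 36: the C15–O acetyl bond and the O–Si bonds at O8 and O15 are cut. An acetate cannot pass the amide-base enolisation, so C15 stays silylated until the end. The forward steps need fluoride conditions that spare the methylene lactone and the angelate, then acylation of the primary allylic hydroxyl in preference to the hindered C8 hydroxyl.

36 to 33 to 32: the C12–O6 acyl bond is cut, giving a 2-methylene-1,4-diol masked as a silylene. The methylene lactone would not survive base, borane or irradiation, so it is made late. The forward oxidation must touch only the primary allylic alcohol; O8 is blocked so that only the 6,12-lactone can form, and C2 is already acylated so that its allylic alcohol cannot be re-oxidised.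

32 to 31 to 30: the C2–O acyl bond and the C2–H bond are cut. C2 becomes the ketone that enol ether hydrolysis delivers directly. The forward steps need a reagent-controlled reduction in a flexible ring and an acylation that keeps the Z geometry of the angelate.

30 to 29 to 28: the C2 carbonyl is taken back to its silyl enol ether and the C5–C10 bond is re-formed on paper. The medium ring and both alkene geometries are exchanged for two stereocentres of a cis-decalin. The forward step needs the correct sense of conrotation and cold handling of the triene.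

28 to 27 to 26 to 25: the enol O–Si bond and the two O–Si bonds of the silylene are cut, and the primary silyl ether is restored. The bridge is there to fix the ring-B chair. The forward steps need kinetic deprotonation at C1 and selective removal of a primary silyl ether.

25 to 24 to 23: the C3=C4 π bond and the C6–H bond are cut, leaving a C6 ketone and a C2 enol ether. The forward order matters: C6 is reduced first, so that C5–H is never flanked by a ketone and a vinylogous ketone. Hydride must come from the β face.

23 to 17 plus 22: C1–C10 and C4–C5 are cut. One step then builds ring A, the quaternary C10 and the cis fusion from a ring-B enone and a siloxy diene. It needs activation of a β-methyl enone and addition anti to the C7 and C8 substituents. A stepwise ring-A synthesis from a C10 ketone (C5 acylation, conjugate allylation, ozonolysis, aldol) was set aside for four reasons: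
- C5 and C9 of such a ketone differ only through C7.
- The allyl group would meet an axial silyloxy group on either face of C10.
- C5 would be set by an enolate protonation.
- Ozone would not spare C11=C13.

22 to 21 to 19 plus 20, and 19 to 18: the enol O–Si bond, the C3=C4 bond (cross-metathesis) and an O–Si bond are cut, reaching allyl alcohol and methyl vinyl ketone.

17 to 15 to 14 to 12: the C5=C10 π bond, the C6 carbonyl and the C10–C14 bond are cut. The enone is reached regiospecifically because only C5 lies between the C6 ketone and the C10 carbinol. The forward steps must avoid loss of the C8 silyloxy group.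

12 to 11 to 10 to 9: two O–Si bonds are cut and the C10 ketone is traced to C1 of quinic acid (glycol cleavage after reduction). The lactone of 9 keeps O5 (the future O8) distinct from O3 (the future O6) until both are needed.

9 to 6 to 5 to 4: C11=C13, C7–H and C7=C11 are cut, so the side chain comes from a C4 ketone by olefination, hydrogenation and methylenation. The bicyclic lactone must direct hydrogen to one face.

4 to 3 to 2 to 1: the C4 carbonyl, one O–Si bond and the lactone C–O bond are cut, reaching quinic acid, which supplies ring B and the absolute configuration.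

## Other disconnections considered

Alternative 1: The cut is C5–C6 together with the C12–O6 acyl bond. In the forward step CrCl2 with catalytic NiCl2 would turn the C5 alkenyl iodide of the seco ester A1 into an alkenylchromium species that adds to the C6 aldehyde; the chromium alkoxide would then close onto the C12 methyl ester to give the lactone A2.
- In its favour: ring and lactone form in one flask, both alkene geometries are fixed beforehand in an open chain, and the organochromium reagent tolerates the acetate, the angelate and the acrylate.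
- Against it here: C6 would be set during a ten-membered ring closure with only the adjacent C7 centre to guide it. The aldehyde carbon C6 sits next to C7, whose hydrogen is α to the aldehyde and γ to the acrylate, so epimerisation or migration of the double bond is likely. The open-chain C7/C8 pair and the Z-configured C1=C10 iodide precursor would all have to be built separately.
- Comparison: structurally it sets one ring stereocentre in the closing step, whereas the chosen plan fixes C6–C8 in a six-membered ring before the medium ring exists. Mechanistically it is a polar addition with an entropic penalty, against a unimolecular pericyclic cleavage. After the key step it is better than the chosen plan: A2 is one desilylation from the target, against seven steps here. Its route to A1 would be at least as long as the route to 28.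

Alternative 2: The cut is C6–C7. In the forward step n-BuLi would remove a propargylic hydrogen at C6 of the thirteen-membered ether A3; the carbanion would bond to C7 through the C13–C11–C7 allyl unit, contracting the ring to the cyclodecenynol A4 and releasing the C6 hydroxyl and the C11=C13 methylene.
- In its favour: ring contractions of this kind to ten-membered carbocycles are well precedented, and on this point the alternative is better supported than the chosen key step. C6 and C7 are formed together, with the hydroxyl and the methylene ready for the lactone.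
- Against it here: A4 still lacks C15, and its C4–C5 alkyne must become a ring-trans trisubstituted alkene carrying a hydroxymethyl group, which is a hard late transformation in a strained ring. The sense of induction at C6/C7 would rest on the remote C8 and C2 centres or on a chiral base. C12 still has to be oxidised and C2 deprotected and acylated.
- Comparison: structurally it creates the C6/C7 pair that the chosen plan takes from quinic acid. Mechanistically it is an anionic sigmatropic shift, equal in elegance, but it needs strong base where the chosen plan needs light. In step economy it is worse after the key step because of the C4/C15 problem.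

Alternative 3: The cut is C1–C2. In the forward step CrCl2 with catalytic NiCl2 would convert the Z-configured C1 alkenyl iodide of the lactone aldehyde A5 into an alkenylchromium species that adds to the C2 aldehyde, closing the ring onto the preformed trans-lactone and giving the alcohol A6.
- In its favour: the lactone and the C6–C8 triad are in place, only C2 is new, and A6 is two steps from the target (angeloylation, desilylation). On end-game step economy it is better than the chosen plan, and it equals it in leaving both alkene geometries unambiguous.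
- Against it here: C2 would be set by the conformation of a closing ten-membered ring far from any stereocentre, whereas the chosen plan sets C2 by a chiral catalyst. The C2 aldehyde is β,γ-unsaturated and prone to slip into conjugation. The methylene lactone would have to survive the whole synthesis of A5.
- Comparison: structurally it is the most convergent of the three. Mechanistically it shares the entropic burden of Alternative 1. Its total length is probably similar to the chosen plan, because the lactone-bearing open chain with three contiguous centres needs its own multi-step synthesis.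

Key step: step 22

Remark: quinic acid numbering is used for 1–10 and germacrane numbering from 11 on; β is the face of ring B carrying O8, the C7 side chain and C14, and α is the face of O6. Compound 5 is an E/Z mixture, 7 and 8 are side-chain epimers, 13–16 are C10 epimers and 23/24 are C4 epimers; each mixture converges later, so these positions carry no descriptor. The hexalin entering the key step is used as 28, with O6 and O12 tied in a di-tert-butylsilylene and O8 as a TBS ether.

## Route

Step 1
Reactants: 1 (−)-quinic acid
Product: 2 quinide (1,5-lactone of 1)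
Conditions: TsOH·H2O (cat.), toluene/DMF, reflux, Dean–Stark
Reagents that add atoms: none
Why: Acid-catalysed lactonisation of the cis-related C1 carboxyl and C5 hydroxyl with azeotropic removal of water. It ties up O5 and leaves O3 and O4 free; no stereocentre is touched.

Step 2
Reactants: 2 quinide
Product: 3 3-O-triethylsilylquinide
Conditions: TESCl (1.1 equiv), imidazole, DMF, −10 °C
Reagents that add atoms: chlorotriethylsilane, CC[Si](Cl)(CC)CC
Why: Silylation of the equatorial C3 hydroxyl in preference to the axial C4 and tertiary C1 hydroxyls, a steric selection known for quinide with bulky silyl chlorides.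

Step 3
Reactants: 3 3-O-triethylsilylquinide
Product: 4 4-oxo-3-O-triethylsilylquinide
Conditions: Dess–Martin periodinane, CH2Cl2, 0 °C to rt
Reagents that add atoms: none
Why: Dess–Martin oxidation of the only secondary alcohol; the tertiary hydroxyl is inert and the non-basic medium avoids epimerisation of the doubly α-oxygenated ketone.

Step 4
Reactants: 4 4-oxo-3-O-triethylsilylquinide
Product: 5 4-(2-methoxy-2-oxoethylidene)-4-deoxy-3-O-triethylsilylquinide (E/Z)
Conditions: (MeO)2P(O)CH2CO2Me, LiCl, DBU, MeCN, 0 °C to rt
Reagents that add atoms: trimethyl phosphonoacetate, COC(=O)CP(=O)(OC)OC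
Why: Horner–Wadsworth–Emmons olefination under Masamune–Roush conditions, mild enough for the base-sensitive ketone. The alkene geometry is irrelevant because step 5 saturates it.

Step 5
Reactants: 5 ylidene ester
Product: 6 4-deoxy-4-(2-methoxy-2-oxoethyl)-3-O-triethylsilylquinide (side chain equatorial, cis to O5, trans to O3)
Conditions: H2 (1 atm), Pd/C, EtOAc, rt
Reagents that add atoms: none
Why: Heterogeneous hydrogenation from the face away from the lactone bridge, which carries only two axial hydrogens. The new C4–H is axial and the side chain equatorial, which sets the future C7 cis to O8 and trans to O6.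

Step 6
Reactants: 6 saturated ester
Product: 9 4-deoxy-4-(3-methoxy-3-oxoprop-1-en-2-yl)-3-O-triethylsilylquinide, via Mannich base 7 (not isolated), via ammonium iodide 8 (not isolated)
Conditions: LiN(i-Pr)2 (2.3 equiv), THF, −78 °C; CH2=NMe2+ I−, −78 to 0 °C; MeI, MeOH, rt; aq. NaHCO3
Reagents that add atoms: N,N-dimethylmethyleneiminium iodide (Eschenmoser's salt), C=[N+](C)C.[I-]
Why: Ester enolate Mannich reaction, quaternisation and E1cB elimination, the classical α-methylenation. The bridgehead lactone has no α-hydrogen, and the C4 centre is β to the ester and is not touched.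

Step 7
Reactants: 9 acrylate
Product: 10 tetraol 1-(hydroxymethyl)-4-(3-hydroxyprop-1-en-2-yl)-3-(triethylsilyloxy)cyclohexane-1,5-diol
Conditions: i-Bu2AlH (7 equiv), CH2Cl2, −78 to 0 °C; Rochelle salt
Reagents that add atoms: none
Why: Aluminium hydride reduction of the lactone to the diol and 1,2-reduction of the acrylate to the allylic alcohol. It frees O5 (the future O8) while O3 (the future O6) stays silylated.

Step 8
Reactants: 10 tetraol
Product: 11 ring-B ketone (C10 ketone; 6α-OTES, 7β-(3-hydroxyprop-1-en-2-yl), 8β-OH)
Conditions: NaIO4, THF/pH 7 buffer, 0 °C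
Reagents that add atoms: none
Why: Malaprade cleavage of the only vicinal diol gives the ketone; the neutral medium spares the β-hydroxy ketone.

Step 9
Reactants: 11 ring-B ketone
Product: 12 8β,12-bis(TBS) ether of 11
Conditions: TBSOTf (2.2 equiv), 2,6-lutidine, CH2Cl2, −78 °C
Reagents that add atoms: tert-butyldimethylsilyl triflate, CC(C)(C)[Si](C)(C)OS(=O)(=O)C(F)(F)F
Why: Silyl triflate silylation of the primary and the hindered axial secondary hydroxyl at low temperature. O6 keeps its more labile TES group for selective release.

Step 10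
Reactants: 12 bis(TBS) ketone
Product: 14 10-methyl-6α,10-diol (8β-OTBS, 12-OTBS), via tertiary carbinol 13 (not isolated)
Conditions: MeMgBr, CeCl3, THF, −78 °C; aq. NH4Cl; then PPTS (cat.), MeOH/CH2Cl2, 0 °C
Reagents that add atoms: methylmagnesium bromide, C[Mg]Br
Why: Cerium-mediated Grignard 1,2-addition installs C14 without enolisation or β-elimination. Mild acid methanolysis then removes the secondary TES ether in preference to the TBS ethers; the C10 configuration is irrelevant.

Step 11
Reactants: 14 diol
Product: 15 6-oxo-10-hydroxy-10-methyl ketone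
Conditions: Dess–Martin periodinane, CH2Cl2, 0 °C
Reagents that add atoms: none
Why: Dess–Martin oxidation of the only secondary alcohol; the tertiary carbinol is untouched.

Step 12
Reactants: 15 β-hydroxy ketone
Product: 17 (5R,6R)-5-(tert-butyldimethylsilyloxy)-3-methyl-6-[3-(tert-butyldimethylsilyloxy)prop-1-en-2-yl]cyclohex-2-en-1-one (C6 ketone, C5=C10), via mesylate 16 (not isolated)
Conditions: MsCl, Et3N, CH2Cl2, 0 °C to rt
Reagents that add atoms: none
Why: Mesylation of the tertiary β-hydroxy ketone and E1cB elimination. Only C5 lies between the ketone and C10, so the conjugated C5=C10 enone forms regiospecifically.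

Step 13
Reactants: 18 allyl alcohol
Product: 19 allyl tert-butyldiphenylsilyl ether
Conditions: TBDPSCl, imidazole, CH2Cl2, rt
Reagents that add atoms: tert-butylchlorodiphenylsilane, CC(C)(C)[Si](Cl)(c1ccccc1)c1ccccc1
Why: Standard silylation of a primary alcohol.

Step 14
Reactants: 19 allyl silyl ether; 20 methyl vinyl ketone (3 equiv)
Product: 21 (E)-5-(tert-butyldiphenylsilyloxy)pent-3-en-2-one
Conditions: second-generation Grubbs catalyst RuCl2(PCy3)(H2IMes)(=CHPh) (5 mol%), CH2Cl2, 40 °C
Reagents that add atoms: none
Why: Olefin cross-metathesis of a terminal alkene with an electron-poor enone partner, which gives the E-enone; ethene is lost.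

Step 15
Reactants: 21 enone
Product: 22 (E)-2-(tert-butyldimethylsilyloxy)-5-(tert-butyldiphenylsilyloxy)penta-1,3-diene
Conditions: TBSOTf, Et3N, Et2O, 0 °C
Reagents that add atoms: tert-butyldimethylsilyl triflate, CC(C)(C)[Si](C)(C)OS(=O)(=O)C(F)(F)F
Why: Soft enolisation of the methyl ketone on its methyl side gives the 2-siloxy-1,3-diene with the E alkene retained.

Step 16
Reactants: 17 ring-B enone; 22 siloxy diene (1.5 equiv)
Product: 23 cis-fused octalinone (C2(OTBS)=C3, C4–CH2OTBDPS, 5β-H, 10β-CH3, C6 ketone, 7β side chain, 8β-OTBS)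
Conditions: HNTf2 (10 mol%), CH2Cl2, −78 to −40 °C
Reagents that add atoms: none
Why: Triflimide generates a silyl triflimide that activates the hindered β-methyl enone; Mukaiyama–Michael addition and ring closure amount to a Diels–Alder reaction, a known way to cis-fused angular-methyl decalins. The nucleophilic C1 terminus bonds to C10 and C4 to C5 (siloxy para, substituent ortho to the carbonyl-bearing carbon). The diene adds anti to the β-oriented C7 and C8 substituents, so C1 and C4 are α and H5 and C14 are β.

Step 17
Reactants: 23 cycloadduct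
Product: 24 6α-alcohol of 23
Conditions: LiBH(s-Bu)3, THF, −78 °C; aq. NH4Cl
Reagents that add atoms: none
Why: Bulky trialkylborohydride reduction by equatorial attack on the ring-B chair that keeps the 8-OTBS group equatorial and away from C14. Hydride then enters from the β face and gives the 6α-alcohol trans to the side chain; the cold, fast reduction leaves C5 untouched.

Step 18
Reactants: 24 silyl enol ether alcohol
Product: 25 cis-fused hexalinone (C2 ketone, C3=C4, 15-OTBDPS, 6α-OH, 8β-OTBS, 12-OTBS)
Conditions: Pd(OAc)2 (1.1 equiv), MeCN, rt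
Reagents that add atoms: none
Why: Saegusa–Ito oxidation: the palladium enolate at C3 undergoes β-hydride elimination from C4, giving the C3=C4 enone regiospecifically. It follows the C6 reduction so that C5–H is never doubly activated.

Step 19
Reactants: 25 enone
Product: 26 6α,12-diol
Conditions: HF·pyridine, pyridine, THF, 0 °C
Reagents that add atoms: none
Why: Buffered fluoride cleaves the primary allylic TBS ether faster than the hindered secondary TBS and the TBDPS ethers.

Step 20
Reactants: 26 diol
Product: 27 O6,O12-di-tert-butylsilylene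
Conditions: t-Bu2Si(OTf)2, 2,6-lutidine, CH2Cl2, 0 °C
Reagents that add atoms: di-tert-butylsilyl bis(triflate), CC(C)(C)[Si](OS(=O)(=O)C(F)(F)F)(OS(=O)(=O)C(F)(F)F)C(C)(C)C
Why: Silylene formation across the only two free hydroxyls. The seven-membered ring can span O6 and C11 only when they are gauche, which holds C6–O and C7–C11 equatorial on ring B.

Step 21
Reactants: 27 bridged enone
Product: 28 cis-fused 2-(triethylsilyloxy)hexalin 1,3-diene (C1=C2–C3=C4)
Conditions: LiN(i-Pr)2 (1.3 equiv), TESCl (1.5 equiv), THF, −78 °C; Et3N, pentane, filtration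
Reagents that add atoms: chlorotriethylsilane, CC[Si](Cl)(CC)CC
Why: Kinetic deprotonation at C1 with in situ silylation gives the cross-conjugated silyl dienol ether; the γ-hydrogens at C5 and C15 are not removed under kinetic conditions.

Step 22
Reactants: 28 siloxy hexalin diene
Product: 29 ten-membered trienol silyl ether (cyclodeca-1(10),2,4-triene; C1=C10 ring-cis, C2=C3 ring-cis, C4=C5 ring-trans)
Conditions: hν (300 nm, Pyrex), degassed pentane, −78 °C, partial conversion
Reagents that add atoms: none
Why: Excitation of the homoannular 2-siloxy-1,3-diene triggers a conrotatory six-electron electrocyclic opening that cleaves the shared C5–C10 bond and leaves C1=C10, C2=C3 and C4=C5. The closest known reaction type is the photochemical opening of eudesmane-type hexalin 1,3-dienes to germacratrienes, as in provitamin D to previtamin D. No ring is closed: the ten-membered ring appears by cleavage, no stereocentre is formed, and C5 and C10 are lost while C6, C7 and C8 are spectators. Because the diene is cis-fused, conrotation turns one ring-B bond outward and the other inward, giving one ring-trans and one ring-cis terminal alkene. The step needs torquoselectivity: C6 outward (ring-trans C4=C5) and C9 inward (ring-cis C1=C10). The opening follows the helicity of the ground-state diene, the substituent pseudo-equatorial on ring A turning outward; the silylene fixes the ring-B chair in which C5–C4 is axial, so C6 is pseudo-equatorial and C9 pseudo-axial on ring A. Low temperature, long-wavelength light and partial conversion should suppress thermal disrotatory reclosure, hydrogen shifts and secondary photochemistry, and the enol ether allows immediate cold hydrolysis.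

Step 23
Reactants: 29 trienol silyl ether
Product: 30 skipped dienone (C2 ketone, C1=C10, C4=C5)
Conditions: Bu4NF (1.05 equiv), AcOH (1.05 equiv), THF, −78 °C
Reagents that add atoms: none
Why: Fluoride cleaves the silyl dienol ether far faster than the alkyl silyl ethers and the silylene; kinetic protonation at C3 gives the β,γ-unsaturated enone and leaves the C4=C5 geometry intact.

Step 24
Reactants: 30 dienone
Product: 31 (2S)-allylic alcohol
Conditions: (R)-2-methyl-CBS-oxazaborolidine (0.3 equiv), catecholborane, toluene, −78 °C
Reagents that add atoms: none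
Why: Corey–Bakshi–Shibata reduction with the alkenyl side (C1) as the large group; the R catalyst should deliver hydride to the face that gives the 2S alcohol. Catecholborane avoids hydroboration of the alkenes.

Step 25
Reactants: 31 alcohol
Product: 32 2-O-angelate
Conditions: LiN(SiMe3)2, THF, −78 °C; (Z)-2-methylbut-2-enoic anhydride, −78 to 0 °C
Reagents that add atoms: angelic anhydride, C/C=C(/C)C(=O)OC(=O)/C(C)=C\C
Why: Acylation of the lithium alkoxide with the anhydride at low temperature, without a nucleophilic catalyst, so the Z ester is not isomerised to the tiglate.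

Step 26
Reactants: 32 angelate
Product: 33 6α,12-diol
Conditions: HF·pyridine, pyridine, THF, 0 °C
Reagents that add atoms: none
Why: Fluoride cleavage of the seven-membered dialkoxysilane in preference to the hindered secondary TBS and the TBDPS ethers.

Step 27
Reactants: 33 diol
Product: 36 6α,12-lactone (8-O-TBS, 15-O-TBDPS), via hydroxy enal 34 (not isolated), via lactol 35 (not isolated)
Conditions: TEMPO (0.2 equiv), PhI(OAc)2 (2.5 equiv), CH2Cl2, rt
Reagents that add atoms: none
Why: Oxoammonium oxidation of the primary allylic alcohol to the enal, which closes onto O6; the lactol is oxidised on to the lactone (oxidative lactonisation of a 1,4-diol). With O8 and O15 blocked only the trans-fused 6,12-lactone can form.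

Step 28
Reactants: 36 lactone
Product: 37 8β,15-diol
Conditions: HF·pyridine (excess), THF, 0 °C to rt
Reagents that add atoms: none
Why: Acidic fluoride removes the TBS and TBDPS ethers without the basic conditions that would damage the methylene lactone or move the esters.

Step 29
Reactants: 37 diol
Product: 38 target CNP0129394.1
Conditions: AcCl (1.05 equiv), 2,4,6-collidine, CH2Cl2, −78 °C
Reagents that add atoms: acetyl chloride, CC(Cl)=O
Why: Selective acetylation of the primary allylic hydroxyl over the hindered secondary C8 hydroxyl with a weak, hindered base at low temperature.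

## Compound list

1 | (−)-quinic acid, (1S,3R,4S,5R)-1,3,4,5-tetrahydroxycyclohexane-1-carboxylic acid | C1[C@H]([C@H]([C@@H](C[C@@]1(C(=O)O)O)O)O)O | starting material
2 | quinide, (1S,3R,4R,5R)-1,3,4-trihydroxy-6-oxabicyclo[3.2.1]octan-7-one | C1[C@H]([C@H]([C@@H](C[C@@]1(C2=O)O)O2)O)O | intermediate
3 | 3-O-triethylsilylquinide | C1[C@H]([C@H]([C@@H](C[C@@]1(C2=O)O)O2)O)O[Si](CC)(CC)CC | intermediate
4 | 4-oxo-3-O-triethylsilylquinide | C1[C@H](C(=O)[C@@H](C[C@@]1(C2=O)O)O2)O[Si](CC)(CC)CC | intermediate
5 | 4-(2-methoxy-2-oxoethylidene)-4-deoxy-3-O-triethylsilylquinide (E/Z) | C1[C@H](C(=CC(=O)OC)[C@@H](C[C@@]1(C2=O)O)O2)O[Si](CC)(CC)CC | intermediate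
6 | 4-deoxy-4-(2-methoxy-2-oxoethyl)-3-O-triethylsilylquinide, side chain cis to O5 | C1[C@H]([C@@H]([C@@H](C[C@@]1(C2=O)O)O2)CC(=O)OC)O[Si](CC)(CC)CC | intermediate
7 | Mannich base, 4-[3-(dimethylamino)-1-methoxy-1-oxopropan-2-yl] analogue of 6 | C1[C@H]([C@@H]([C@@H](C[C@@]1(C2=O)O)O2)C(CN(C)C)C(=O)OC)O[Si](CC)(CC)CC | intermediate (not isolated)
8 | trimethylammonium iodide of 7 | C1[C@H]([C@@H]([C@@H](C[C@@]1(C2=O)O)O2)C(C[N+](C)(C)C)C(=O)OC)O[Si](CC)(CC)CC.[I-] | intermediate (not isolated)
9 | 4-deoxy-4-(3-methoxy-3-oxoprop-1-en-2-yl)-3-O-triethylsilylquinide | C1[C@H]([C@@H]([C@@H](C[C@@]1(C2=O)O)O2)C(=C)C(=O)OC)O[Si](CC)(CC)CC | intermediate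
10 | 1-(hydroxymethyl)-4-(3-hydroxyprop-1-en-2-yl)-3-(triethylsilyloxy)cyclohexane-1,5-diol, C3–C5 as in 9 | C1[C@H]([C@@H]([C@@H](C[C@@]1(CO)O)O)C(=C)CO)O[Si](CC)(CC)CC | intermediate
11 | ring-B ketone: C10 ketone, 6α-OTES, 7β-(3-hydroxyprop-1-en-2-yl), 8β-OH | C1[C@H]([C@@H]([C@@H](CC1=O)O)C(=C)CO)O[Si](CC)(CC)CC | intermediate
12 | 8β,12-bis(TBS) ether of 11 | C1[C@H]([C@@H]([C@@H](CC1=O)O[Si](C)(C)C(C)(C)C)C(=C)CO[Si](C)(C)C(C)(C)C)O[Si](CC)(CC)CC | intermediate
13 | 10-hydroxy-10-methyl carbinol of 12 (C10 epimers) | C1[C@H]([C@@H]([C@@H](CC1(C)O)O[Si](C)(C)C(C)(C)C)C(=C)CO[Si](C)(C)C(C)(C)C)O[Si](CC)(CC)CC | intermediate (not isolated)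
14 | 10-methyl-6α,10-diol, 8β-OTBS, 12-OTBS | C1[C@H]([C@@H]([C@@H](CC1(C)O)O[Si](C)(C)C(C)(C)C)C(=C)CO[Si](C)(C)C(C)(C)C)O | intermediate
15 | 6-oxo-10-hydroxy-10-methyl ketone, 8β-OTBS, 12-OTBS | C1C(=O)[C@@H]([C@@H](CC1(C)O)O[Si](C)(C)C(C)(C)C)C(=C)CO[Si](C)(C)C(C)(C)C | intermediate
16 | 10-mesylate of 15 | C1C(=O)[C@@H]([C@@H](CC1(C)OS(C)(=O)=O)O[Si](C)(C)C(C)(C)C)C(=C)CO[Si](C)(C)C(C)(C)C | intermediate (not isolated)
17 | (5R,6R)-5-(tert-butyldimethylsilyloxy)-3-methyl-6-[3-(tert-butyldimethylsilyloxy)prop-1-en-2-yl]cyclohex-2-en-1-one | CC1=CC(=O)[C@@H]([C@@H](C1)O[Si](C)(C)C(C)(C)C)C(=C)CO[Si](C)(C)C(C)(C)C | intermediate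
18 | allyl alcohol | C=CCO | starting material
19 | allyl tert-butyldiphenylsilyl ether | C=CCO[Si](c1ccccc1)(c1ccccc1)C(C)(C)C | intermediate
20 | methyl vinyl ketone | CC(=O)C=C | starting material
21 | (E)-5-(tert-butyldiphenylsilyloxy)pent-3-en-2-one | CC(=O)/C=C/CO[Si](c1ccccc1)(c1ccccc1)C(C)(C)C | intermediate
22 | (E)-2-(tert-butyldimethylsilyloxy)-5-(tert-butyldiphenylsilyloxy)penta-1,3-diene | C=C(O[Si](C)(C)C(C)(C)C)/C=C/CO[Si](c1ccccc1)(c1ccccc1)C(C)(C)C | intermediate
23 | cis-fused octalinone: C2(OTBS)=C3, C4–CH2OTBDPS (epimers), 5β-H, 10β-CH3, C6 ketone, 7β side chain (12-OTBS), 8β-OTBS | C=C(CO[Si](C)(C)C(C)(C)C)[C@H]1C(=O)[C@@H]2C(CO[Si](c3ccccc3)(c3ccccc3)C(C)(C)C)C=C(O[Si](C)(C)C(C)(C)C)C[C@]2(C)C[C@H]1O[Si](C)(C)C(C)(C)C | intermediate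
24 | 6α-alcohol of 23 | C=C(CO[Si](C)(C)C(C)(C)C)[C@H]1[C@H](O)[C@@H]2C(CO[Si](c3ccccc3)(c3ccccc3)C(C)(C)C)C=C(O[Si](C)(C)C(C)(C)C)C[C@]2(C)C[C@H]1O[Si](C)(C)C(C)(C)C | intermediate
25 | cis-fused hexalinone: C2 ketone, C3=C4, 15-OTBDPS, 5β-H, 10β-CH3, 6α-OH, 8β-OTBS, 12-OTBS | C=C(CO[Si](C)(C)C(C)(C)C)[C@H]1[C@H](O)[C@@H]2C(CO[Si](c3ccccc3)(c3ccccc3)C(C)(C)C)=CC(=O)C[C@]2(C)C[C@H]1O[Si](C)(C)C(C)(C)C | intermediate
26 | 6α,12-diol of 25 | C=C(CO)[C@H]1[C@H](O)[C@@H]2C(CO[Si](c3ccccc3)(c3ccccc3)C(C)(C)C)=CC(=O)C[C@]2(C)C[C@H]1O[Si](C)(C)C(C)(C)C | intermediate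
27 | O6,O12-di-tert-butylsilylene of 26 | C=C(CO[Si]3(C(C)(C)C)C(C)(C)C)[C@H]1[C@H](O3)[C@@H]2C(CO[Si](c4ccccc4)(c4ccccc4)C(C)(C)C)=CC(=O)C[C@]2(C)C[C@H]1O[Si](C)(C)C(C)(C)C | intermediate
28 | cis-fused 2-(triethylsilyloxy)hexalin 1,3-diene, O6,O12-silylene, 8β-OTBS, 15-OTBDPS | C=C(CO[Si]3(C(C)(C)C)C(C)(C)C)[C@H]1[C@H](O3)[C@@H]2C(CO[Si](c4ccccc4)(c4ccccc4)C(C)(C)C)=CC(O[Si](CC)(CC)CC)=C[C@]2(C)C[C@H]1O[Si](C)(C)C(C)(C)C | intermediate
29 | ten-membered trienol silyl ether (cyclodeca-1(10),2,4-triene, C2-OTES) | C=C(CO[Si]3(C(C)(C)C)C(C)(C)C)[C@H]1[C@H](O3)/C=C(\CO[Si](c2ccccc2)(c2ccccc2)C(C)(C)C)/C=C(O[Si](CC)(CC)CC)\C=C(\C)C[C@H]1O[Si](C)(C)C(C)(C)C | intermediate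
30 | skipped dienone (C2 ketone, ring-cis C1=C10, ring-trans C4=C5) | C=C(CO[Si]3(C(C)(C)C)C(C)(C)C)[C@H]1[C@H](O3)/C=C(\CO[Si](c2ccccc2)(c2ccccc2)C(C)(C)C)/CC(=O)/C=C(/C)C[C@H]1O[Si](C)(C)C(C)(C)C | intermediate
31 | (2S)-alcohol | C=C(CO[Si]3(C(C)(C)C)C(C)(C)C)[C@H]1[C@H](O3)/C=C(\CO[Si](c2ccccc2)(c2ccccc2)C(C)(C)C)/C[C@H](O)/C=C(/C)C[C@H]1O[Si](C)(C)C(C)(C)C | intermediate
32 | 2-O-angelate | C=C(CO[Si]3(C(C)(C)C)C(C)(C)C)[C@H]1[C@H](O3)/C=C(\CO[Si](c2ccccc2)(c2ccccc2)C(C)(C)C)/C[C@H](OC(=O)/C(C)=C\C)/C=C(/C)C[C@H]1O[Si](C)(C)C(C)(C)C | intermediate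
33 | 6α,12-diol angelate | C=C(CO)[C@H]1[C@H](O)/C=C(\CO[Si](c2ccccc2)(c2ccccc2)C(C)(C)C)/C[C@H](OC(=O)/C(C)=C\C)/C=C(/C)C[C@H]1O[Si](C)(C)C(C)(C)C | intermediate
34 | 6α-hydroxy C12 enal | C=C(C=O)[C@H]1[C@H](O)/C=C(\CO[Si](c2ccccc2)(c2ccccc2)C(C)(C)C)/C[C@H](OC(=O)/C(C)=C\C)/C=C(/C)C[C@H]1O[Si](C)(C)C(C)(C)C | intermediate (not isolated)
35 | 6α,12-lactol (C12 epimers) | C=C1C(O)O[C@@H]2/C=C(\CO[Si](c3ccccc3)(c3ccccc3)C(C)(C)C)C[C@H](OC(=O)/C(C)=C\C)/C=C(/C)C[C@@H](O[Si](C)(C)C(C)(C)C)[C@@H]12 | intermediate (not isolated)
36 | 6α,12-lactone, 8-O-TBS, 15-O-TBDPS | C=C1C(=O)O[C@@H]2/C=C(\CO[Si](c3ccccc3)(c3ccccc3)C(C)(C)C)C[C@H](OC(=O)/C(C)=C\C)/C=C(/C)C[C@@H](O[Si](C)(C)C(C)(C)C)[C@@H]12 | intermediate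
37 | 8β,15-diol (15-deacetyl target) | C=C1C(=O)O[C@@H]2/C=C(\CO)C[C@H](OC(=O)/C(C)=C\C)/C=C(/C)C[C@@H](O)[C@@H]12 | intermediate
38 | CNP0129394.1 | C=C1C(=O)O[C@@H]2/C=C(\COC(C)=O)C[C@H](OC(=O)/C(C)=C\C)/C=C(/C)C[C@@H](O)[C@@H]12 | target

## Step count and risks

Total: 29 steps (26 in the main line, 3 for diene 22). Longest linear sequence: 26 steps (steps 1–12 and 16–29).

Step 22 (key step). The opening may proceed through the other ring-B conformer and turn C6 inward, giving the 1(10)-trans,4-cis triene. The triene may also reclose thermally or undergo hydrogen shifts and secondary photoreactions before it is hydrolysed. The silylene holds ring B only through a seven-membered ring, and the axial 8-silyloxy group is syn to C14 in the required chair. The fallback replaces the silylene by the trans-fused lactone itself, a five-membered lock; it sets out from 26 and returns at 36. Oxidative lactonisation of 26 (TEMPO, PhI(OAc)2) would give the lactone-fused hexalinone F1. Conjugate addition of dimethylamine would mask the methylene lactone as the amine adduct F2. LiN(i-Pr)2 and TESCl would give the lactone-locked siloxy diene F3, and irradiation as in step 22 the triene F4. Cold fluoride would give the dienone F5, CBS reduction the alcohol F6 and angeloylation the ester F7. Quaternisation with MeI and elimination with NaHCO3 would restore the methylene lactone and deliver 36.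

Step 16. The β,β-disubstituted enone may add too slowly, the reaction may stop after the first C–C bond, or the acid may cause loss of the 8-silyloxy group and aromatisation of ring B. The fallback separates the two bond formations; it sets out from 17 and 22 and returns at 23. A TiCl4-mediated Mukaiyama–Michael addition would form C1–C10 and give, after work-up, the diketone F8. Its C6 ketone would then be enol-silylated and closed onto the enone (TBSOTf, Et3N, an intramolecular Mukaiyama–Michael addition) to give 23.

Step 17. Hydride delivery from the α face would give the 6β-alcohol if the ring-B chair with axial 8-silyloxy is populated or the axial side chain blocks the β face. The fallback inverts instead of relying on facial control; it sets out from the 6β-alcohol F9 and returns at 24. Mitsunobu reaction (4-nitrobenzoic acid, PPh3, DIAD) would give the inverted 6α-ester F10, and K2CO3 in MeOH would release 24.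

Step 12 (with steps 10 and 11). Base may enolise C7 of the β-hydroxy ketone or of the enone, with loss of the C8 silanol and aromatisation; retro-aldol cleavage of the tertiary aldol is also possible. The fallback reaches 17 without a tertiary carbinol; it sets out from 12 and returns at 17. Methanolysis of the TES ether would give the β-hydroxy ketone F11 and Dess–Martin oxidation the cyclohexane-1,3-dione F12. Triflation at the less hindered oxygen would give the vinylogous triflate F13, and addition–elimination with Me2CuLi would put the methyl group on C10.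

Step 24. Facial selectivity may be poor in the flexible ten-membered ring, and the Lewis acid may move the C4=C5 double bond of the skipped dienone into conjugation. The fallback turns the wrong epimer to account; it sets out from the (2R)-alcohol F14 and returns at 32. Mitsunobu esterification with angelic acid (PPh3, DIAD) would install the angelate with inversion at C2.

## Further compounds

F1 | step 22 | lactone-fused hexalinone (6α,12-olide of 26) | C=C(C(=O)O3)[C@H]1[C@H]3[C@@H]2C(CO[Si](c4ccccc4)(c4ccccc4)C(C)(C)C)=CC(=O)C[C@]2(C)C[C@H]1O[Si](C)(C)C(C)(C)C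
F2 | step 22 | 13-(dimethylamino) adduct of F1 (C11 epimers) | CN(C)CC(C(=O)O3)[C@H]1[C@H]3[C@@H]2C(CO[Si](c4ccccc4)(c4ccccc4)C(C)(C)C)=CC(=O)C[C@]2(C)C[C@H]1O[Si](C)(C)C(C)(C)C
F3 | step 22 | lactone-locked 2-(triethylsilyloxy)hexalin 1,3-diene | CN(C)CC(C(=O)O3)[C@H]1[C@H]3[C@@H]2C(CO[Si](c4ccccc4)(c4ccccc4)C(C)(C)C)=CC(O[Si](CC)(CC)CC)=C[C@]2(C)C[C@H]1O[Si](C)(C)C(C)(C)C
F4 | step 22 | lactone-fused trienol silyl ether | CN(C)CC(C(=O)O3)[C@H]1[C@H]3/C=C(\CO[Si](c2ccccc2)(c2ccccc2)C(C)(C)C)/C=C(O[Si](CC)(CC)CC)\C=C(\C)C[C@H]1O[Si](C)(C)C(C)(C)C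
F5 | step 22 | lactone-fused skipped dienone | CN(C)CC(C(=O)O3)[C@H]1[C@H]3/C=C(\CO[Si](c2ccccc2)(c2ccccc2)C(C)(C)C)/CC(=O)/C=C(/C)C[C@H]1O[Si](C)(C)C(C)(C)C
F6 | step 22 | lactone-fused (2S)-alcohol | CN(C)CC(C(=O)O3)[C@H]1[C@H]3/C=C(\CO[Si](c2ccccc2)(c2ccccc2)C(C)(C)C)/C[C@H](O)/C=C(/C)C[C@H]1O[Si](C)(C)C(C)(C)C
F7 | step 22 | lactone-fused 2-O-angelate, amine adduct | CN(C)CC(C(=O)O3)[C@H]1[C@H]3/C=C(\CO[Si](c2ccccc2)(c2ccccc2)C(C)(C)C)/C[C@H](OC(=O)/C(C)=C\C)/C=C(/C)C[C@H]1O[Si](C)(C)C(C)(C)C
F8 | step 16 | Michael adduct: C6 ketone with 10β-methyl and 10α-[(E)-5-(tert-butyldiphenylsilyloxy)-2-oxopent-3-enyl] | C=C(CO[Si](C)(C)C(C)(C)C)[C@H]1C(=O)C[C@](C)(CC(=O)/C=C/CO[Si](c2ccccc2)(c2ccccc2)C(C)(C)C)C[C@H]1O[Si](C)(C)C(C)(C)C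
F9 | step 17 | 6β-alcohol (C6 epimer of 24) | C=C(CO[Si](C)(C)C(C)(C)C)[C@H]1[C@@H](O)[C@@H]2C(CO[Si](c3ccccc3)(c3ccccc3)C(C)(C)C)C=C(O[Si](C)(C)C(C)(C)C)C[C@]2(C)C[C@H]1O[Si](C)(C)C(C)(C)C
F10 | step 17 | 6α-(4-nitrobenzoate) of 24 | C=C(CO[Si](C)(C)C(C)(C)C)[C@H]1[C@H](OC(=O)c3ccc(cc3)[N+](=O)[O-])[C@@H]2C(CO[Si](c4ccccc4)(c4ccccc4)C(C)(C)C)C=C(O[Si](C)(C)C(C)(C)C)C[C@]2(C)C[C@H]1O[Si](C)(C)C(C)(C)C
F11 | step 12 | C10 ketone with 6α-OH, 8β-OTBS, 12-OTBS | C1[C@H]([C@@H]([C@@H](CC1=O)O[Si](C)(C)C(C)(C)C)C(=C)CO[Si](C)(C)C(C)(C)C)O
F12 | step 12 | cyclohexane-1,3-dione (C6 and C10 ketones) | C1C(=O)[C@@H]([C@@H](CC1=O)O[Si](C)(C)C(C)(C)C)C(=C)CO[Si](C)(C)C(C)(C)C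
F13 | step 12 | vinylogous triflate (C10–OTf, C6 ketone) | FC(F)(F)S(=O)(=O)OC1=CC(=O)[C@@H]([C@@H](C1)O[Si](C)(C)C(C)(C)C)C(=C)CO[Si](C)(C)C(C)(C)C
F14 | step 24 | (2R)-alcohol (C2 epimer of 31) | C=C(CO[Si]3(C(C)(C)C)C(C)(C)C)[C@H]1[C@H](O3)/C=C(\CO[Si](c2ccccc2)(c2ccccc2)C(C)(C)C)/C[C@@H](O)/C=C(/C)C[C@H]1O[Si](C)(C)C(C)(C)C
A1 | alternative 1 | seco ester: C5 alkenyl iodide, C6 aldehyde, C12 methyl ester | C=C(C(=O)OC)[C@@H](C=O)[C@H](O[Si](CC)(CC)CC)C/C(C)=C\[C@@H](OC(=O)/C(C)=C\C)C/C(COC(C)=O)=C/I
A2 | alternative 1 | C8 triethylsilyl ether of the target | C=C1C(=O)O[C@@H]2/C=C(\COC(C)=O)C[C@H](OC(=O)/C(C)=C\C)/C=C(/C)C[C@@H](O[Si](CC)(CC)CC)[C@@H]12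
A3 | alternative 2 | thirteen-membered propargylic C6–O–C13 ether (ring-cis C7=C11 assumed) | O1CC#CC[C@H](OCc2ccc(OC)cc2)/C=C(/C)C[C@@H](O[Si](C(C)C)(C(C)C)C(C)C)/C=C(/CO[Si](CC)(CC)CC)C1
A4 | alternative 2 | ten-membered cyclodecenynol with C6 and C7 set | C=C(CO[Si](CC)(CC)CC)[C@H]1[C@H](O)C#CC[C@H](OCc2ccc(OC)cc2)/C=C(/C)C[C@H]1O[Si](C(C)C)(C(C)C)C(C)C
A5 | alternative 3 | lactone aldehyde with (Z)-C1 alkenyl iodide | C=C1C(=O)O[C@H](/C=C(\COC(C)=O)CC=O)[C@H]1[C@H](O[Si](CC)(CC)CC)C/C(C)=C\I
A6 | alternative 3 | ten-membered C2 alcohol, C8 triethylsilyl ether | C=C1C(=O)O[C@@H]2/C=C(\COC(C)=O)C[C@H](O)/C=C(/C)C[C@@H](O[Si](CC)(CC)CC)[C@@H]12
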